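**Retrosynthetic overview**
1. Succedaneaflavanone is C2-symmetric: two identical (2S)-flavanone halves joined C6–C6''. Every step after the biaryl bond is run in two directions, and the last step is global O-debenzylation.
2. Each pyranone ring C is not closed as a six-membered ring. It is made from a benzofuran-3-one ring (O1, C2, C4, C4a, C8a) by adding C3 as a cyclopropane CH2 and then opening the C2–C4 bond with base, a one-carbon ring expansion done twice in one operation.
3. Enabling feature: C2 carries both the ring oxygen O1 and ring B. In the cyclopropanolate the bond from the carbinol carbon (future C4) to C2 is therefore the one that breaks, and rear-side protonation of C2 turns the quaternary cyclopropane centre into the (2S) centre.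
4. The two furanone rings come from a double intramolecular Friedel–Crafts acylation of a bis(aryloxy)arylacetic acid. O1 is the only oxygen para to the biaryl bond, which fixes the 6,6'' (not 8,8'') connectivity.
5. Order of ring formation: biaryl bond between two ring A units (oxidative homocoupling), then two furanone rings, then two cyclopropanes (asymmetric Simmons–Smith), then two rings C (ring expansion). Rings A and B are bought.

Key step: step 9

Assumption: the configuration of the C6–C6'' biaryl axis is not part of the given structure, so it is left unassigned and rotamers about it are carried through together; the enantiomer of the chiral ligand in step 8 is to be matched to the required (1aR,6bR) configuration.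

**Route**

Step 1
Reactants: 1 3,5-bis(benzyloxy)phenol
Product: 2 [3,5-bis(benzyloxy)phenoxy]triisopropylsilane
Conditions: i-Pr3SiCl, imidazole, DMF, rt
Reagents that add atoms: chlorotriisopropylsilane, CC(C)[Si](Cl)(C(C)C)C(C)C
Why: Silyl ether formation masks the oxygen that will become O1 with a bulky, non-directing group, so the C–H between the two benzyloxy groups is the only site left for the directed metalation of step 2.

Step 2
Reactants: 2 [3,5-bis(benzyloxy)phenoxy]triisopropylsilane (two molecules)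
Product: 4 2,2',6,6'-tetrakis(benzyloxy)-4,4'-bis(triisopropylsilyloxy)-1,1'-biphenyl, via aryllithium 3 (not isolated)
Conditions: n-BuLi, TMEDA, THF, 0 °C; then CuCl2, −78 °C → rt
Reagents that add atoms: none
Why: Directed ortho-metalation between the two benzyloxy groups, followed by CuCl2-mediated oxidative homocoupling of the aryllithium, should give the tetra-ortho-oxygenated biaryl with the two future O1 oxygens para to the new bond.

Step 3
Reactants: 5 methyl 2-[4-(benzyloxy)phenyl]acetate
Product: 7 methyl 2-bromo-2-[4-(benzyloxy)phenyl]acetate (racemic), via lithium enolate 6 (not isolated)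
Conditions: LiN(SiMe3)2, THF, −78 °C; then NBS, −78 °C
Reagents that add atoms: N-bromosuccinimide, O=C1CCC(=O)N1Br
Why: Electrophilic α-bromination of the ester enolate puts the leaving group on the carbon that becomes C2, without touching the benzylic OCH2Ph position that a radical bromination would attack.

Step 4
Reactants: 4 2,2',6,6'-tetrakis(benzyloxy)-4,4'-bis(triisopropylsilyloxy)-1,1'-biphenyl; 7 methyl 2-bromo-2-[4-(benzyloxy)phenyl]acetate (2.2 equiv)
Product: 9 dimethyl 2,2'-{[2,2',6,6'-tetrakis(benzyloxy)-1,1'-biphenyl-4,4'-diyl]bis(oxy)}bis{2-[4-(benzyloxy)phenyl]acetate} (mixture of diastereomers), via dicesium bisphenoxide 8 (not isolated)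
Conditions: CsF, DMF, rt; then 7, 0 °C → rt
Reagents that add atoms: none
Why: Fluoride desilylation frees only the two phenoxides para to the biaryl bond, and their Williamson etherification (SN2 at the activated α-bromo ester) forms both O1–C2 bonds; the two new stereocentres are erased in step 7.

Step 5
Reactants: 9 the bis(aryloxy) diester
Product: 10 2,2'-{[2,2',6,6'-tetrakis(benzyloxy)-1,1'-biphenyl-4,4'-diyl]bis(oxy)}bis{2-[4-(benzyloxy)phenyl]acetic acid}
Conditions: LiOH·H2O, THF/MeOH/H2O, rt; then 1 M HCl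
Reagents that add atoms: lithium hydroxide, [Li+].[OH-]
Why: Saponification of the two methyl esters gives the diacid for acylation and leaves the benzyl ethers untouched.

Step 6
Reactants: 10 the bis(aryloxy) diacid
Product: 12 4,4',6,6'-tetrakis(benzyloxy)-2,2'-bis[4-(benzyloxy)phenyl]-[5,5'-bi(1-benzofuran)]-3,3'(2H,2'H)-dione (stereoisomer mixture at C2 and C2'), via bis(acid chloride) 11 (not isolated)
Conditions: (COCl)2, DMF (cat.), CH2Cl2, 0 °C; then ZnCl2, 0 °C → rt (argon)
Reagents that add atoms: none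
Why: Intramolecular Friedel–Crafts acylation of each phloroglucinol-type ring at the carbon ortho to the aryloxy oxygen closes both five-membered furanone rings; the two ortho positions of each ring are equivalent, so one regioisomer results.

Step 7
Reactants: 12 the bis(benzofuran-3-one)
Product: 13 4,4',6,6'-tetrakis(benzyloxy)-2,2'-bis[4-(benzyloxy)phenyl]-3,3'-bis(triethylsilyloxy)-5,5'-bi(1-benzofuran)
Conditions: Et3SiOTf, Et3N, CH2Cl2, −78 → 0 °C (argon, crude 12)
Reagents that add atoms: triethylsilyl trifluoromethanesulfonate, CC[Si](CC)(CC)OS(=O)(=O)C(F)(F)F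
Why: Soft enolisation and O-silylation are driven by aromatisation to the benzofuran; this removes the labile C2 centres and protects the oxidation-prone 2-aryl ketone as an electron-rich silyl enol ether.

Step 8
Reactants: 13 the bis(3-silyloxybenzofuran)
Product: 14 (1aR,6bR,1a'R,6b'R)-4,4',6,6'-tetrakis(benzyloxy)-1a,1a'-bis[4-(benzyloxy)phenyl]-6b,6b'-bis(triethylsilyloxy)-1a,1a',6b,6b'-tetrahydro-1H,1'H-5,5'-bi(cyclopropa[b][1]benzofuran)
Conditions: Et2Zn, CH2I2, N-Boc-Val-Pro-OMe (L,L or D,D enantiomer, whichever gives 1aR,6bR), CH2Cl2, −40 → 0 °C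
Reagents that add atoms: diiodomethane, ICI
Why: Proposed new method: a zinc carbenoid made from Et2Zn and CH2I2 and carrying the deprotonated dipeptide as chiral ligand should transfer CH2 in a concerted butterfly transition state to the electron-rich C2=C3 enol ether bond of each benzofuran, the ligand shielding one face so that the (1aR,6bR) cyclopropane forms twice; the closest known reaction type is the dipeptide-mediated asymmetric Simmons–Smith cyclopropanation of silyl enol ethers of aryl ketones, which has not been shown on a tetrasubstituted enol ether inside a benzofuran, and because the reagent acts twice, minor-face attack should end up mainly in a separable diastereomer.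

Step 9
Reactants: 14 the bis(silyloxycyclopropane)
Product: 16 (2S,2''S)-5,5'',7,7''-tetrakis(benzyloxy)-2,2''-bis[4-(benzyloxy)phenyl]-[6,6''-bichromane]-4,4''-dione (hexa-O-benzyl succedaneaflavanone), via bis-cyclopropanolate 15 (not isolated)
Conditions: Bu4NF (2.2 equiv), THF/MeOH (4:1), −78 → −30 °C; then AcOH, −30 °C
Reagents that add atoms: none
Why: Fluoride removes both silyl groups, and each cyclopropanolate opens by heterolysis of the bond shared by the three- and five-membered rings (carbinol carbon to C1a), because this puts the developing negative charge on the carbon stabilised by ring B and the aryloxy oxygen rather than on the CH2 group; methanol protonates that carbon as the bond breaks (homoenolate-type SE2 protonolysis), so the carbinol carbon becomes the C4 ketone, the cyclopropane CH2 becomes C3 and the furanone is enlarged to the pyranone ring C. The closest known reaction type is the base-induced ring opening of 2-arylcyclopropanols, which cleaves towards the benzylic carbon with inversion at that carbon. No ring is closed: each ring C arises by one-carbon ring expansion, through cleavage of the zero-atom bridge of the oxabicyclo[3.1.0]hexane unit. Each C2 stereocentre is controlled by the configuration of C1a in 14: rear-side protonation is expected to convert 1aR into 2S, while the carbinol stereocentre is erased. The step needs internal rather than external C–C cleavage, secured by the aryl and oxygen substituents on C1a, and stereospecific protonation without later retro-oxa-Michael scrambling, secured by the protic medium, the low temperature and the AcOH quench before warming.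

Step 10
Reactants: 16 hexa-O-benzyl succedaneaflavanone
Product: 17 succedaneaflavanone, (2S,2''S)-5,5'',7,7''-tetrahydroxy-2,2''-bis(4-hydroxyphenyl)-[6,6''-bichromane]-4,4''-dione
Conditions: H2 (1 atm), Pd/C (10%), EtOAc/MeOH, rt
Reagents that add atoms: none
Why: Hydrogenolysis of the six aryl benzyl ethers under neutral conditions should free all phenols without base, so the retro-oxa-Michael-prone C2 centres and the C4 ketones are preserved; the reaction is stopped at full debenzylation.

**Compound list**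
1 | 3,5-bis(benzyloxy)phenol | Oc1cc(OCc2ccccc2)cc(OCc2ccccc2)c1 | starting material
2 | [3,5-bis(benzyloxy)phenoxy]triisopropylsilane | CC(C)[Si](Oc1cc(OCc2ccccc2)cc(OCc2ccccc2)c1)(C(C)C)C(C)C | intermediate
3 | [2,6-bis(benzyloxy)-4-(triisopropylsilyloxy)phenyl]lithium | [Li]c1c(OCc2ccccc2)cc(O[Si](C(C)C)(C(C)C)C(C)C)cc1OCc1ccccc1 | intermediate
4 | 2,2',6,6'-tetrakis(benzyloxy)-4,4'-bis(triisopropylsilyloxy)-1,1'-biphenyl | CC(C)[Si](Oc1cc(OCc2ccccc2)c(-c2c(OCc3ccccc3)cc(O[Si](C(C)C)(C(C)C)C(C)C)cc2OCc2ccccc2)c(OCc2ccccc2)c1)(C(C)C)C(C)C | intermediate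
5 | methyl 2-[4-(benzyloxy)phenyl]acetate | COC(=O)Cc1ccc(OCc2ccccc2)cc1 | starting material
6 | lithium enolate of methyl 2-[4-(benzyloxy)phenyl]acetate | [Li+].COC([O-])=Cc1ccc(OCc2ccccc2)cc1 | intermediate
7 | methyl 2-bromo-2-[4-(benzyloxy)phenyl]acetate (racemic) | COC(=O)C(Br)c1ccc(OCc2ccccc2)cc1 | intermediate
8 | dicesium 2,2',6,6'-tetrakis(benzyloxy)-1,1'-biphenyl-4,4'-diolate | [Cs+].[Cs+].[O-]c1cc(OCc2ccccc2)c(-c2c(OCc3ccccc3)cc([O-])cc2OCc2ccccc2)c(OCc2ccccc2)c1 | intermediate
9 | dimethyl 2,2'-{[2,2',6,6'-tetrakis(benzyloxy)-1,1'-biphenyl-4,4'-diyl]bis(oxy)}bis{2-[4-(benzyloxy)phenyl]acetate} (diastereomer mixture) | COC(=O)C(Oc1cc(OCc2ccccc2)c(-c2c(OCc3ccccc3)cc(OC(C(=O)OC)c3ccc(OCc4ccccc4)cc3)cc2OCc2ccccc2)c(OCc2ccccc2)c1)c1ccc(OCc2ccccc2)cc1 | intermediate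
10 | 2,2'-{[2,2',6,6'-tetrakis(benzyloxy)-1,1'-biphenyl-4,4'-diyl]bis(oxy)}bis{2-[4-(benzyloxy)phenyl]acetic acid} | OC(=O)C(Oc1cc(OCc2ccccc2)c(-c2c(OCc3ccccc3)cc(OC(C(=O)O)c3ccc(OCc4ccccc4)cc3)cc2OCc2ccccc2)c(OCc2ccccc2)c1)c1ccc(OCc2ccccc2)cc1 | intermediate
11 | bis(acid chloride) of 10 | ClC(=O)C(Oc1cc(OCc2ccccc2)c(-c2c(OCc3ccccc3)cc(OC(C(Cl)=O)c3ccc(OCc4ccccc4)cc3)cc2OCc2ccccc2)c(OCc2ccccc2)c1)c1ccc(OCc2ccccc2)cc1 | intermediate
12 | 4,4',6,6'-tetrakis(benzyloxy)-2,2'-bis[4-(benzyloxy)phenyl]-[5,5'-bi(1-benzofuran)]-3,3'(2H,2'H)-dione | O=C1C(c2ccc(OCc3ccccc3)cc2)Oc2cc(OCc3ccccc3)c(-c3c(OCc4ccccc4)cc4OC(c5ccc(OCc6ccccc6)cc5)C(=O)c4c3OCc3ccccc3)c(OCc3ccccc3)c21 | intermediate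
13 | 4,4',6,6'-tetrakis(benzyloxy)-2,2'-bis[4-(benzyloxy)phenyl]-3,3'-bis(triethylsilyloxy)-5,5'-bi(1-benzofuran) | CC[Si](CC)(CC)Oc1c(-c2ccc(OCc3ccccc3)cc2)oc2cc(OCc3ccccc3)c(-c3c(OCc4ccccc4)cc4oc(-c5ccc(OCc6ccccc6)cc5)c(O[Si](CC)(CC)CC)c4c3OCc3ccccc3)c(OCc3ccccc3)c12 | intermediate
14 | (1aR,6bR,1a'R,6b'R)-bis(silyloxycyclopropane) of step 8 | CC[Si](CC)(CC)O[C@@]12C[C@]1(c1ccc(OCc3ccccc3)cc1)Oc1cc(OCc3ccccc3)c(-c3c(OCc4ccccc4)cc4O[C@@]5(c6ccc(OCc7ccccc7)cc6)C[C@@]5(O[Si](CC)(CC)CC)c4c3OCc3ccccc3)c(OCc3ccccc3)c12 | intermediate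
15 | bis(tetrabutylammonium) (1aR,6bR,1a'R,6b'R)-bis-cyclopropanolate | [O-][C@@]12C[C@]1(c1ccc(OCc3ccccc3)cc1)Oc1cc(OCc3ccccc3)c(-c3c(OCc4ccccc4)cc4O[C@@]5(c6ccc(OCc7ccccc7)cc6)C[C@@]5([O-])c4c3OCc3ccccc3)c(OCc3ccccc3)c12.CCCC[N+](CCCC)(CCCC)CCCC.CCCC[N+](CCCC)(CCCC)CCCC | intermediate
16 | (2S,2''S)-5,5'',7,7''-tetrakis(benzyloxy)-2,2''-bis[4-(benzyloxy)phenyl]-[6,6''-bichromane]-4,4''-dione | O=C1C[C@@H](c2ccc(OCc3ccccc3)cc2)Oc2cc(OCc3ccccc3)c(-c3c(OCc4ccccc4)cc4c(c3OCc3ccccc3)C(=O)C[C@@H](c3ccc(OCc5ccccc5)cc3)O4)c(OCc3ccccc3)c21 | intermediate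
17 | succedaneaflavanone | O=C1C[C@@H](c2ccc(O)cc2)Oc2cc(O)c(-c3c(O)cc4c(c3O)C(=O)C[C@@H](c3ccc(O)cc3)O4)c(O)c21 | target

**Step count and risks**

Total step count: 10. Longest linear sequence: 9 steps (steps 1, 2, 4, 5, 6, 7, 8, 9, 10); step 3 prepares the side-chain bromide.

Step 8 (first risk). The ligand-bound carbenoid may transfer CH2 too slowly to the hindered, partly aromatic tetrasubstituted enol ether, or the external ligand may not discriminate the two faces well enough. The fallback uses a covalently bound auxiliary and known hydroxyl-directed cyclopropanation. It sets out from 12.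
- Acid-catalysed condensation of 12 with (2R,4R)-pentane-2,4-diol (PPTS, toluene, azeotropic removal of water) should give the bis(hydroxypentyl) enol ether F1. The diol enantiomer is chosen so that the next step gives 1aR,6bR; it is drawn for the (2R,4R)-diol.
- Et2Zn and CH2I2 in Et2O form a zinc alkoxide on the free hydroxyl, which delivers CH2 intramolecularly to one face and should give the bis-cyclopropane F2.
- Dess–Martin periodinane oxidises the two auxiliary hydroxyls to the bis(oxopentyl) ether F3.
- Bu4NOH in THF/MeOH at −30 °C eliminates pent-3-en-2-one and releases bis-cyclopropanolate 15, which ring-expands as in step 9.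
The fallback comes back to the route at 16.

Step 9 (second risk). Protonation may lose stereochemical fidelity, either by front-side delivery or through a free, configurationally labile benzylic anion, and the product may partly ring-open by retro-oxa-Michael reaction in the basic medium. The fallback keeps the ring expansion but sets C2 afterwards by known chemistry. It sets out from 14, whose configuration then no longer matters.
- Ito–Saegusa oxidative ring opening (FeCl3, DMF, 0 °C) should give the bis(2-chloroflavanone) F4.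
- NaOAc in MeOH removes HCl to give the bis-flavone F5 (hexa-O-benzyl 6,6''-biapigenin).
- Asymmetric hydrogenation with the Ru–NHC catalyst made from [Ru(cod)(2-methylallyl)2], (R,R)-SINpEt·HBF4 and KOt-Bu under H2 pressure (ligand enantiomer chosen for 2S) should give the bis(cis-flavan-4-ol) F6.
- Dess–Martin periodinane oxidises the two carbinols.
The fallback comes back to the route at 16.

Step 2 (third risk). n-BuLi may deprotonate a benzylic OCH2Ph group (followed by Wittig rearrangement), or the two doubly ortho-substituted aryl copper species may be protonated or couple poorly. The fallback avoids both the organolithium and the oxidative coupling. It sets out from 2.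
- Electrophilic iodination with N-iodosuccinimide (MeCN, 0 °C) should go to the position between the two benzyloxy groups, the other two positions being shielded by the triisopropylsilyloxy group, and give aryl iodide F7.
- Classical Ullmann reductive homocoupling (activated Cu powder, DMF, 140 °C) joins two molecules of F7.
The fallback comes back to the route at 4.

Further compounds
F1 | step 8 | 4,4',6,6'-tetrakis(benzyloxy)-2,2'-bis[4-(benzyloxy)phenyl]-3,3'-bis{[(2R,4R)-4-hydroxypentan-2-yl]oxy}-5,5'-bi(1-benzofuran) | C[C@@H](O)C[C@@H](C)Oc1c(-c2ccc(OCc3ccccc3)cc2)oc2cc(OCc3ccccc3)c(-c3c(OCc4ccccc4)cc4oc(-c5ccc(OCc6ccccc6)cc5)c(O[C@H](C)C[C@@H](C)O)c4c3OCc3ccccc3)c(OCc3ccccc3)c12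
F2 | step 8 | (1aR,6bR,1a'R,6b'R)-bis-cyclopropane carrying [(2R,4R)-4-hydroxypentan-2-yl]oxy groups at C6b and C6b' | C[C@@H](O)C[C@@H](C)O[C@@]12C[C@]1(c1ccc(OCc3ccccc3)cc1)Oc1cc(OCc3ccccc3)c(-c3c(OCc4ccccc4)cc4O[C@@]5(c6ccc(OCc7ccccc7)cc6)C[C@@]5(O[C@H](C)C[C@@H](C)O)c4c3OCc3ccccc3)c(OCc3ccccc3)c12
F3 | step 8 | (1aR,6bR,1a'R,6b'R)-bis-cyclopropane carrying [(2R)-4-oxopentan-2-yl]oxy groups at C6b and C6b' | CC(=O)C[C@@H](C)O[C@@]12C[C@]1(c1ccc(OCc3ccccc3)cc1)Oc1cc(OCc3ccccc3)c(-c3c(OCc4ccccc4)cc4O[C@@]5(c6ccc(OCc7ccccc7)cc6)C[C@@]5(O[C@H](C)CC(C)=O)c4c3OCc3ccccc3)c(OCc3ccccc3)c12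
F4 | step 9 | 5,5'',7,7''-tetrakis(benzyloxy)-2,2''-bis[4-(benzyloxy)phenyl]-2,2''-dichloro-[6,6''-bichromane]-4,4''-dione (stereoisomer mixture) | O=C1CC(Cl)(c2ccc(OCc3ccccc3)cc2)Oc2cc(OCc3ccccc3)c(-c3c(OCc4ccccc4)cc4c(c3OCc3ccccc3)C(=O)CC(Cl)(c3ccc(OCc5ccccc5)cc3)O4)c(OCc3ccccc3)c21
F5 | step 9 | 5,5'',7,7''-tetrakis(benzyloxy)-2,2''-bis[4-(benzyloxy)phenyl]-4H,4''H-[6,6''-bichromene]-4,4''-dione | O=c1cc(-c2ccc(OCc3ccccc3)cc2)oc2cc(OCc3ccccc3)c(-c3c(OCc4ccccc4)cc4oc(-c5ccc(OCc6ccccc6)cc5)cc(=O)c4c3OCc3ccccc3)c(OCc3ccccc3)c12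
F6 | step 9 | (2S,4S,2''S,4''S)-5,5'',7,7''-tetrakis(benzyloxy)-2,2''-bis[4-(benzyloxy)phenyl]-[6,6''-bichromane]-4,4''-diol | O[C@H]1C[C@@H](c2ccc(OCc3ccccc3)cc2)Oc2cc(OCc3ccccc3)c(-c3c(OCc4ccccc4)cc4c(c3OCc3ccccc3)[C@@H](O)C[C@@H](c3ccc(OCc5ccccc5)cc3)O4)c(OCc3ccccc3)c21
F7 | step 2 | [3,5-bis(benzyloxy)-4-iodophenoxy]triisopropylsilane | CC(C)[Si](Oc1cc(OCc2ccccc2)c(I)c(OCc2ccccc2)c1)(C(C)C)C(C)C
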